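**Retrosynthetic overview**

1. Target 31 ⇐ 28 by desilylation, C14 acetylation and Horner–Wadsworth–Emmons methylenation at C11; 28 ⇐ 27 by closing the ten-membered carbocycle at C3–C4.
2. 27 ⇐ 21: the γ-lactone comes from the C7–C8 epoxide, opened at C7 by a phosphonoacetate tethered on O6 (then angelate on the freed C8–OH); 21 ⇐ 20 by Sharpless epoxidation.
3. 20 ⇐ alkyne 17 + (Z)-3-iodobut-2-enal 14 (catalytic asymmetric alkenylzinc addition sets C6); 17 ⇐ Wittig of ylide 10 with boryl aldehyde 6 (C1=C10); 6 ⇐ (S)-benzyl glycidyl ether (C2).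
4. Enabling feature: C3 is a primary sp3 carbon carrying boron beside the C2 silyl ether, and it faces the (Z)-C4–I iodoalkene; the chain between them is folded by the Z C4=C5 alkene (iodine cis to C6), the C1=C10 alkene (C2 cis to C9) and the trans-fused γ-lactone on C6/C7, whose C11 carries a phosphonate in place of the exocyclic methylene.
5. Ring order: γ-lactone (step 15), then ten-membered carbocycle (step 17); the exocyclic C11=C13 methylene is made last (step 20).

Key step: step 17

Remark: germacrane numbering is used for all intermediates (C1–C10 ring carbons, C11–C13 lactone carbons, C14 on C10, C15 on C4); C11 of 24–30 is epimerisable and is drawn as the expected 7,11-trans epimer.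

**Route**

Step 1
Reactants: 1 (S)-benzyl glycidyl ether
Product: 2 (R)-1-(benzyloxy)-3-iodopropan-2-ol
Conditions: LiI (1.5 equiv), AcOH (1.5 equiv), THF, 0 °C to rt
Reagents that add atoms: lithium iodide, [Li+].[I-]
Why: Regioselective SN2 opening of the terminal epoxide by iodide at the CH2 carbon (C3) leaves the C2–O bond untouched, so C2 of the target is taken from the chiral pool (the descriptor changes only because iodine raises the priority of C3).

Step 2
Reactants: 2 (R)-1-(benzyloxy)-3-iodopropan-2-ol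
Product: 3 tert-butyldimethylsilyl ether of 2
Conditions: TBSCl, imidazole, DMF, rt
Reagents that add atoms: tert-butyldimethylsilyl chloride, CC(C)(C)[Si](C)(C)Cl
Why: Standard silylation of the secondary alcohol protects the future C2 hydroxyl as the ether that is carried to step 18.

Step 3
Reactants: 3 tert-butyldimethylsilyl ether of 2
Product: 4 (S)-1-(benzyloxy)-2-(tert-butyldimethylsilyloxy)-3-(pinacolatoboryl)propane
Conditions: B2pin2 (1.5 equiv), CuI (10 mol %), PPh3 (13 mol %), LiOMe (2 equiv), DMF, rt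
Reagents that add atoms: bis(pinacolato)diboron, CC1(C)OB(OC1(C)C)B1OC(C)(C)C(C)(C)O1
Why: Copper-catalysed borylation of a primary alkyl iodide installs the C3–B bond early, before any alkene is present that a transient C3 radical could attack; C2 is not involved.

Step 4
Reactants: 4 (S)-1-(benzyloxy)-2-(tert-butyldimethylsilyloxy)-3-(pinacolatoboryl)propane
Product: 5 (S)-2-(tert-butyldimethylsilyloxy)-3-(pinacolatoboryl)propan-1-ol
Conditions: H2 (1 atm), Pd(OH)2/C, EtOAc, rt
Reagents that add atoms: none
Why: Hydrogenolysis of the benzyl ether is clean at this stage because no alkene or iodide is present and alkyl pinacol boronates are inert to it.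

Step 5
Reactants: 5 (S)-2-(tert-butyldimethylsilyloxy)-3-(pinacolatoboryl)propan-1-ol
Product: 6 (S)-2-(tert-butyldimethylsilyloxy)-3-(pinacolatoboryl)propanal
Conditions: Dess–Martin periodinane, CH2Cl2, 0 °C to rt
Reagents that add atoms: none
Why: Dess–Martin oxidation gives the α-silyloxy aldehyde (C1) under neutral conditions that neither epimerise C2 nor oxidise the C–B bond.

Step 6
Reactants: 7 ethyl (triphenyl-λ5-phosphanylidene)acetate (2.0 equiv), 8 propargyl bromide
Product: 10 ethyl 2-(triphenyl-λ5-phosphanylidene)pent-4-ynoate, via alkylated phosphonium bromide 9 (not isolated)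
Conditions: CHCl3, reflux; filtration
Reagents that add atoms: none
Why: C-alkylation of the stabilised ylide followed by transylidation (the second equivalent of 7 deprotonates 9) gives the α-propargyl ylide that supplies C7–C10 and C14.

Step 7
Reactants: 11 but-2-yn-1-ol
Product: 13 (Z)-3-iodobut-2-en-1-ol, via cyclic sodium alkenylalanate 12 (not isolated)
Conditions: NaAlH2(OCH2CH2OMe)2 (Red-Al), Et2O, 0 °C to rt; then I2, THF, −78 °C
Reagents that add atoms: iodine, II
Why: Alkoxide-directed trans-hydroalumination places aluminium on the distal alkyne carbon cis to the carbinol, and iodinolysis with retention gives the (Z)-iodoalkene that fixes the C4=C5 geometry of the target.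

Step 8
Reactants: 13 (Z)-3-iodobut-2-en-1-ol
Product: 14 (Z)-3-iodobut-2-enal
Conditions: MnO2 (15 equiv), CH2Cl2, rt, dark
Reagents that add atoms: none
Why: Allylic oxidation with MnO2 under neutral conditions should give the enal (C6) without isomerising the (Z)-iodoalkene.

Step 9
Reactants: 6 (S)-2-(tert-butyldimethylsilyloxy)-3-(pinacolatoboryl)propanal, 10 ethyl 2-(triphenyl-λ5-phosphanylidene)pent-4-ynoate
Product: 15 ethyl (2E,4S)-4-(tert-butyldimethylsilyloxy)-5-(pinacolatoboryl)-2-(prop-2-yn-1-yl)pent-2-enoate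
Conditions: toluene, 80 °C
Reagents that add atoms: none
Why: Wittig olefination with an α-substituted stabilised ylide is E-selective (ester trans to C2), which sets the C1=C10 geometry with C2 cis to C9, and its neutral conditions preserve the α-silyloxy stereocentre.

Step 10
Reactants: 15 ethyl (2E,4S)-4-(tert-butyldimethylsilyloxy)-5-(pinacolatoboryl)-2-(prop-2-yn-1-yl)pent-2-enoate
Product: 16 (2E,4S)-4-(tert-butyldimethylsilyloxy)-5-(pinacolatoboryl)-2-(prop-2-yn-1-yl)pent-2-en-1-ol
Conditions: i-Bu2AlH (2.5 equiv), CH2Cl2, −78 °C; Rochelle salt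
Reagents that add atoms: none
Why: 1,2-Reduction of the conjugated ester with i-Bu2AlH gives the C14 allylic alcohol, the boronate and alkyne being inert.

Step 11
Reactants: 16 (2E,4S)-4-(tert-butyldimethylsilyloxy)-5-(pinacolatoboryl)-2-(prop-2-yn-1-yl)pent-2-en-1-ol
Product: 17 bis-silyl ether of 16 (C14 OTBS)
Conditions: TBSCl, imidazole, CH2Cl2, 0 °C
Reagents that add atoms: tert-butyldimethylsilyl chloride, CC(C)(C)[Si](C)(C)Cl
Why: Silylation keeps C14 as an allylic silyl ether rather than an allylic ester, so that zerovalent palladium has no π-allyl pathway in step 17.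

Step 12
Reactants: 17 bis-silyl ether of 16 (C14 OTBS), 14 (Z)-3-iodobut-2-enal
Product: 20 (2S;6S) divinyl carbinol of the C3–C4 seco chain, via alkenyl(dicyclohexyl)borane 18 (not isolated), via alkenyl(methyl)zinc 19 (not isolated)
Conditions: Cy2BH (1.05 equiv), toluene, 0 °C to rt; Me2Zn (1.1 equiv), −78 °C; (−)-MIB [(2S)-3-exo-morpholinoisoborneol, 5 mol %], then 14 (1.3 equiv), −20 to 0 °C; aq NH4Cl
Reagents that add atoms: none
Why: Syn-hydroboration of the terminal alkyne gives the (E)-alkenylborane, boron–zinc exchange gives the alkenylzinc, and the amino-alcohol-catalysed asymmetric 1,2-addition delivers the alkenyl group to the Si face of 14, setting C6 under ligand control while the E C7=C8 geometry follows from the hydroboration.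

Step 13
Reactants: 20 (2S;6S) divinyl carbinol of the C3–C4 seco chain
Product: 21 (2S;6R;7R;8R) erythro trans-7,8-epoxy alcohol
Conditions: Ti(OiPr)4 (20 mol %), D-(−)-diisopropyl tartrate (24 mol %), t-BuOOH (2 equiv), 4 Å MS, CH2Cl2, −20 °C
Reagents that add atoms: tert-butyl hydroperoxide, CC(C)(C)OO
Why: In this Sharpless asymmetric epoxidation the D-(−)-tartrate catalyst meets the C7=C8 alkene of this C6 epimer as the matched, fast-reacting case and gives the erythro trans-epoxide (7R,8R), while the Z-iodoalkene is mismatched and electron-poor and the C1=C10 alkene has no free allylic hydroxyl.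

Step 14
Reactants: 21 (2S;6R;7R;8R) erythro trans-7,8-epoxy alcohol, 22 (diethoxyphosphoryl)acetic acid
Product: 23 O6 (diethoxyphosphoryl)acetate of 21
Conditions: 22 (1.5 equiv), DCC, DMAP (10 mol %), CH2Cl2, 0 °C to rt
Reagents that add atoms: none
Why: Steglich esterification attaches the C11–C12 unit as a phosphonoacetate on O6 without touching the epoxide.

Step 15
Reactants: 23 O6 (diethoxyphosphoryl)acetate of 21
Product: 24 trans-γ-lactone with C11 phosphonate and free C8 hydroxyl
Conditions: NaH (1.1 equiv), THF, 0 to 50 °C; aq NH4Cl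
Reagents that add atoms: none
Why: Intramolecular SN2 opening of the epoxide by the phosphonate-stabilised carbanion in the 5-exo-tet mode forms C7–C11 with inversion at C7 (hence the trans-lactone) and frees the C8 alkoxide with retention, so C7 and C8 both derive from the epoxide and C11 settles trans to C8 by equilibration.

Step 16
Reactants: 24 trans-γ-lactone with C11 phosphonate and free C8 hydroxyl, 25 angelic acid
Product: 27 C8 angelate (seco boronate), via angelic 2,4,6-trichlorobenzoic anhydride 26 (not isolated)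
Conditions: 25, 2,4,6-trichlorobenzoyl chloride, Et3N, toluene, rt; then 24, toluene, 80 °C
Reagents that add atoms: none
Why: Yamaguchi-type esterification through the mixed anhydride without nucleophilic catalyst should acylate the C8 hydroxyl while avoiding Z to E isomerisation to the tiglate.

Step 17
Reactants: 27 C8 angelate (seco boronate)
Product: 28 ten-membered carbocycle (2,14-bis-silyl ether; C11 phosphonate)
Conditions: PdCl2(dppf)·CH2Cl2 (20 mol %), Cs2CO3 (3 equiv), THF/DMF/H2O (8:2:1), 65 °C, 27 added by syringe pump over 12 h (final 1 mM)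
Reagents that add atoms: none
Why: Zerovalent palladium inserts into the C4–I bond with retention of the Z geometry, the base-activated primary boronate at C3 transmetalates in a two-electron, stereoretentive step (no free radical at C3, hence no scrambling through the neighbouring C1=C10 alkene), and reductive elimination forges C3–C4. The closest known reaction type is the B-alkyl Suzuki–Miyaura macrocyclisation, which has closed nine-membered carbocycles, together with cross-couplings of β-alkoxyalkylboron reagents. The ten-membered carbocycle is closed by an intramolecular C(sp3)–C(sp2) coupling in which the alkenyl carbon C4 becomes a ring atom and the C4=C5 double bond ends endocyclic. No stereocentre is created: the C4=C5 geometry is inherited from 14 and C2, C6, C7 and C8 are untouched. The step needs ring closure over oligomerisation and reductive elimination over β-hydride or β-silyloxy elimination; the two ring-cis alkenes and the trans-lactone fold the chain (helped by pseudo-dilution), the chelating dppf ligand speeds reductive elimination, and the phosphonate at C11 and the silyl ether at C14 remove the Heck and π-allyl side channels that an exocyclic methylene or an allylic acetate would open.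

Step 18
Reactants: 28 ten-membered carbocycle (2,14-bis-silyl ether; C11 phosphonate)
Product: 29 2,14-diol
Conditions: HF·pyridine, pyridine, THF, 0 °C to rt
Reagents that add atoms: none
Why: Fluoride-mediated desilylation removes both tert-butyldimethylsilyl ethers under buffered conditions that should leave lactone, angelate and phosphonate intact.

Step 19
Reactants: 29 2,14-diol
Product: 30 14-acetate
Conditions: AcCl (1.1 equiv), 2,4,6-collidine, CH2Cl2, −78 °C
Reagents that add atoms: acetyl chloride, CC(=O)Cl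
Why: Selective acetylation should take the primary allylic C14 hydroxyl over the secondary C2 hydroxyl by rate difference at low temperature with a hindered base.

Step 20
Reactants: 30 14-acetate
Product: 31 CNP0151426.1
Conditions: 37% aq HCHO, K2CO3, THF, 0 °C to rt
Reagents that add atoms: formaldehyde, C=O
Why: Horner–Wadsworth–Emmons olefination of the lactone α-phosphonate with formaldehyde creates the exocyclic C11=C13 methylene under mild carbonate conditions and removes the C11 stereocentre.

**Compound list**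

1 | (S)-benzyl glycidyl ether [(2S)-2-(benzyloxymethyl)oxirane] | O1C[C@H]1COCc1ccccc1 | starting material
2 | (R)-1-(benzyloxy)-3-iodopropan-2-ol | IC[C@H](O)COCc1ccccc1 | intermediate
3 | (R)-1-(benzyloxy)-2-(tert-butyldimethylsilyloxy)-3-iodopropane | IC[C@H](O[Si](C)(C)C(C)(C)C)COCc1ccccc1 | intermediate
4 | (S)-1-(benzyloxy)-2-(tert-butyldimethylsilyloxy)-3-(4,4,5,5-tetramethyl-1,3,2-dioxaborolan-2-yl)propane | CC1(C)OB(C[C@H](O[Si](C)(C)C(C)(C)C)COCc2ccccc2)OC1(C)C | intermediate
5 | (S)-2-(tert-butyldimethylsilyloxy)-3-(pinacolatoboryl)propan-1-ol | CC1(C)OB(C[C@H](O[Si](C)(C)C(C)(C)C)CO)OC1(C)C | intermediate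
6 | (S)-2-(tert-butyldimethylsilyloxy)-3-(pinacolatoboryl)propanal (C1–C3) | CC1(C)OB(C[C@H](O[Si](C)(C)C(C)(C)C)C=O)OC1(C)C | intermediate
7 | ethyl (triphenyl-λ5-phosphanylidene)acetate | CCOC(=O)C=P(c1ccccc1)(c1ccccc1)c1ccccc1 | starting material
8 | propargyl bromide (3-bromoprop-1-yne) | BrCC#C | starting material
9 | (1-ethoxy-1-oxopent-4-yn-2-yl)triphenylphosphonium bromide | [Br-].CCOC(=O)C(CC#C)[P+](c1ccccc1)(c1ccccc1)c1ccccc1 | intermediate (not isolated)
10 | ethyl 2-(triphenyl-λ5-phosphanylidene)pent-4-ynoate | CCOC(=O)C(CC#C)=P(c1ccccc1)(c1ccccc1)c1ccccc1 | intermediate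
11 | but-2-yn-1-ol | CC#CCO | starting material
12 | sodium 2,2-bis(2-methoxyethoxy)-3-methyl-1-oxa-2-aluminacyclopent-3-en-2-uide (cyclic alkenylalanate; Al cis to the CH2O group) | [Na+].CC1=CCO[Al-]1(OCCOC)OCCOC | intermediate (not isolated)
13 | (Z)-3-iodobut-2-en-1-ol | C/C(I)=C/CO | intermediate
14 | (Z)-3-iodobut-2-enal (C4–C6 and C15) | C/C(I)=C/C=O | intermediate
15 | ethyl (2E,4S)-4-(tert-butyldimethylsilyloxy)-5-(pinacolatoboryl)-2-(prop-2-yn-1-yl)pent-2-enoate | CCOC(=O)/C(CC#C)=C/[C@@H](O[Si](C)(C)C(C)(C)C)CB1OC(C)(C)C(C)(C)O1 | intermediate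
16 | (2E,4S)-4-(tert-butyldimethylsilyloxy)-5-(pinacolatoboryl)-2-(prop-2-yn-1-yl)pent-2-en-1-ol | OC/C(CC#C)=C/[C@@H](O[Si](C)(C)C(C)(C)C)CB1OC(C)(C)C(C)(C)O1 | intermediate
17 | (2E,4S)-1,4-bis(tert-butyldimethylsilyloxy)-5-(pinacolatoboryl)-2-(prop-2-yn-1-yl)pent-2-ene (C14 and C2 silyl ethers; terminal alkyne C7≡C8) | CC(C)(C)[Si](C)(C)OC/C(CC#C)=C/[C@@H](O[Si](C)(C)C(C)(C)C)CB1OC(C)(C)C(C)(C)O1 | intermediate
18 | (E)-alkenyl(dicyclohexyl)borane from 17 (boron on C7) | C1CCC(CC1)B(/C=C/C\C(CO[Si](C)(C)C(C)(C)C)=C/[C@@H](O[Si](C)(C)C(C)(C)C)CB1OC(C)(C)C(C)(C)O1)C1CCCCC1 | intermediate (not isolated)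
19 | (E)-alkenyl(methyl)zinc from 18 (zinc on C7) | C[Zn]/C=C/C\C(CO[Si](C)(C)C(C)(C)C)=C/[C@@H](O[Si](C)(C)C(C)(C)C)CB1OC(C)(C)C(C)(C)O1 | intermediate (not isolated)
20 | divinyl carbinol of the C3–C4 seco chain: C15–C4(I)=C5–C6H(OH)–C7=C8–C9–C10(C14H2OTBS)=C1–C2H(OTBS)–C3H2–Bpin; 4Z (I cis to C6); 7E; 1(10)E (C2 cis to C9); 2S; 6S | C/C(I)=C/[C@@H](O)/C=C/C\C(CO[Si](C)(C)C(C)(C)C)=C/[C@@H](O[Si](C)(C)C(C)(C)C)CB1OC(C)(C)C(C)(C)O1 | intermediate
21 | erythro epoxy alcohol: as 20 with a trans C7–C8 epoxide; 2S; 6R; 7R; 8R | C/C(I)=C/[C@@H](O)[C@H]1O[C@@H]1C\C(CO[Si](C)(C)C(C)(C)C)=C/[C@@H](O[Si](C)(C)C(C)(C)C)CB1OC(C)(C)C(C)(C)O1 | intermediate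
22 | (diethoxyphosphoryl)acetic acid | OC(=O)CP(=O)(OCC)OCC | starting material
23 | O6 (diethoxyphosphoryl)acetate of 21 (configuration as in 21) | C/C(I)=C/[C@@H](OC(=O)CP(=O)(OCC)OCC)[C@H]1O[C@@H]1C\C(CO[Si](C)(C)C(C)(C)C)=C/[C@@H](O[Si](C)(C)C(C)(C)C)CB1OC(C)(C)C(C)(C)O1 | intermediate
24 | trans-γ-lactone (O6–C12; H6 and H7 trans) with C11 diethoxyphosphoryl group and free C8 hydroxyl; 2S; 6S; 7R; 8R; 11S | C/C(I)=C/[C@H]1OC(=O)[C@@H](P(=O)(OCC)OCC)[C@@H]1[C@H](O)C\C(CO[Si](C)(C)C(C)(C)C)=C/[C@@H](O[Si](C)(C)C(C)(C)C)CB1OC(C)(C)C(C)(C)O1 | intermediate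
25 | angelic acid [(Z)-2-methylbut-2-enoic acid] | OC(=O)/C(C)=C\C | starting material
26 | angelic 2,4,6-trichlorobenzoic anhydride | O=C(OC(=O)/C(C)=C\C)c1c(Cl)cc(Cl)cc1Cl | intermediate (not isolated)
27 | C8 angelate of 24 (seco boronate; C3–Bpin and C4–I termini) | C/C(I)=C/[C@H]1OC(=O)[C@@H](P(=O)(OCC)OCC)[C@@H]1[C@H](OC(=O)/C(C)=C\C)C\C(CO[Si](C)(C)C(C)(C)C)=C/[C@@H](O[Si](C)(C)C(C)(C)C)CB1OC(C)(C)C(C)(C)O1 | intermediate
28 | (1(10)E,4Z,2S,6R,7R,8R,11S)-8-angeloyloxy-2,14-bis(tert-butyldimethylsilyloxy)-11-(diethoxyphosphoryl)-13-norgermacra-1(10),4-dien-12,6-olide | CCOP(=O)(OCC)[C@@H]1C(=O)O[C@@H]2/C=C(/C)C[C@H](O[Si](C)(C)C(C)(C)C)/C=C(/CO[Si](C)(C)C(C)(C)C)C[C@@H](OC(=O)/C(C)=C\C)[C@@H]12 | intermediate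
29 | (1(10)E,4Z,2S,6R,7R,8R,11S)-8-angeloyloxy-11-(diethoxyphosphoryl)-2,14-dihydroxy-13-norgermacra-1(10),4-dien-12,6-olide | CCOP(=O)(OCC)[C@@H]1C(=O)O[C@@H]2/C=C(/C)C[C@H](O)/C=C(/CO)C[C@@H](OC(=O)/C(C)=C\C)[C@@H]12 | intermediate
30 | (1(10)E,4Z,2S,6R,7R,8R,11S)-14-acetoxy-8-angeloyloxy-11-(diethoxyphosphoryl)-2-hydroxy-13-norgermacra-1(10),4-dien-12,6-olide | CCOP(=O)(OCC)[C@@H]1C(=O)O[C@@H]2/C=C(/C)C[C@H](O)/C=C(/COC(C)=O)C[C@@H](OC(=O)/C(C)=C\C)[C@@H]12 | intermediate
31 | CNP0151426.1: (1(10)E,4Z,2S,6R,7R,8R)-14-acetoxy-8-angeloyloxy-2-hydroxygermacra-1(10),4,11(13)-trien-12,6-olide | C=C1C(=O)O[C@@H]2/C=C(/C)C[C@H](O)/C=C(/COC(C)=O)C[C@@H](OC(=O)/C(C)=C\C)[C@@H]12 | target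

**Step count and risks**

Total step count: 20. Longest linear sequence: 17 steps (steps 1–5, then 9–20).

Step 17 (ring closure). What may go wrong: oligomerisation outrunning ten-membered ring closure, slow transmetalation of the pinacol boronate with protodeboronation, β-elimination from the C3–palladium intermediate, or ionisation of the allylic lactone C6–O bond by zerovalent palladium. Fallback (ring order reversed): set out from 21 and close the carbocycle before the lactone exists. The same Suzuki–Miyaura conditions applied to 21 should give the macrocyclic epoxy alcohol F1. Esterification with 22 (DCC, DMAP) should give its O6 phosphonoacetate F2. NaH-mediated epoxide opening inside the ring should give the macrocyclic phosphono lactone alcohol F3. Angeloylation as in step 16 comes back to the route at 28.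

Step 15 (lactone formation). What may go wrong: the carbanion must reach C7 through the less favoured s-cis rotamer of the ester tether, so cyclisation may be slow and 6-endo attack at C8 or base-induced decomposition may compete. Fallback (Lewis-acid pathway with a neutral π-nucleophile): set out from 23 and convert it into its trimethylsilyl ketene acetal F4 (Me3SiOTf, Et3N, CH2Cl2, −78 °C). Catalytic Me3SiOTf should then trigger an intramolecular Mukaiyama-type opening of the activated epoxide at C7 to give the C8 trimethylsilyl ether F5. Cleaving that silyl ether (citric acid, MeOH) comes back to the route at 24.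

Step 12 (C6 stereocentre). What may go wrong: insufficient facial selectivity in the alkenyl transfer to 14, or an uncatalysed background addition, eroding the configuration at C6. Fallback (resolution instead of asymmetric catalysis): set out from 17 and run the alkenylzinc addition without ligand, which should give 20 together with its C6 epimer F6. The Sharpless step then acts as a kinetic resolution: with D-(−)-diisopropyl tartrate only 20 is the matched substrate and is epoxidised quickly to the erythro product, while F6 reacts slowly and is separated. The route is rejoined at 21.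

**Further compounds**

F1 | step 17 | macrocyclic epoxy alcohol (C3–C4 closed; C7–C8 trans-epoxide; C6 hydroxyl; 2,14-bis-silyl ether) | C/C1=C/[C@@H](O)[C@H]2O[C@@H]2C\C(CO[Si](C)(C)C(C)(C)C)=C/[C@@H](O[Si](C)(C)C(C)(C)C)C1
F2 | step 17 | O6 (diethoxyphosphoryl)acetate of F1 | C/C1=C/[C@@H](OC(=O)CP(=O)(OCC)OCC)[C@H]2O[C@@H]2C\C(CO[Si](C)(C)C(C)(C)C)=C/[C@@H](O[Si](C)(C)C(C)(C)C)C1
F3 | step 17 | macrocyclic phosphono lactone with free C8 hydroxyl (28 without the angeloyl group) | CCOP(=O)(OCC)[C@@H]1C(=O)O[C@@H]2/C=C(/C)C[C@H](O[Si](C)(C)C(C)(C)C)/C=C(/CO[Si](C)(C)C(C)(C)C)C[C@@H](O)[C@@H]12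
F4 | step 15 | trimethylsilyl ketene acetal of 23 | C/C(I)=C/[C@@H](OC(O[Si](C)(C)C)=CP(=O)(OCC)OCC)[C@H]1O[C@@H]1C\C(CO[Si](C)(C)C(C)(C)C)=C/[C@@H](O[Si](C)(C)C(C)(C)C)CB1OC(C)(C)C(C)(C)O1
F5 | step 15 | C8 trimethylsilyl ether of 24 | C/C(I)=C/[C@H]1OC(=O)[C@@H](P(=O)(OCC)OCC)[C@@H]1[C@H](O[Si](C)(C)C)C\C(CO[Si](C)(C)C(C)(C)C)=C/[C@@H](O[Si](C)(C)C(C)(C)C)CB1OC(C)(C)C(C)(C)O1
F6 | step 12 | C6 epimer of 20 (2S;6R) | C/C(I)=C/[C@H](O)/C=C/C\C(CO[Si](C)(C)C(C)(C)C)=C/[C@@H](O[Si](C)(C)C(C)(C)C)CB1OC(C)(C)C(C)(C)O1
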